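**Plan**

1. Retrosynthesis: cut the C–Cl bond and the two ester C–O bonds (carbinols at C4 and C6), take the hydroxyethyl chain back to a C5 vinyl group and that to a C5 bromide, cut the C2–C3 bond of the cyclopentane, and finally cut the C3a–CHO and C7a–CH2 (methallyl) bonds back to dimethyl 2-bromoisophthalate.
2. Enabling feature: in the five-membered ring, C2 is fully substituted, carries both methyl groups and is bonded to the benzylic C3 methylene. C2 can therefore be a tertiary radical made from a 2-methylallyl group on C7a (one methyl comes from a transferred hydrogen atom), and C3 can be the carbon of an aldehyde tosylhydrazone on C3a that ends as CH2.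
3. Forward, before ring closure: the benzene ring is bought with both ester carbons and the bromine in place; borylation para to bromine, methallylation, ortho-formylation and hydrazone formation follow. The cyclopentane, the only ring made, closes in step 5.
4. Forward, after ring closure: bromide to vinyl, reduction of both esters, butanoylation of the less hindered C6 carbinol, acetylation of C4, and only then hydroboration–oxidation and chlorination of the vinyl group, so that no hydroxyethyl or chloroethyl chain ever sits beside an ester it could lactonise with.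
5. Stereochemistry: the target is achiral; the one stereocentre that appears (C3 of the cyclised hydrazide) is racemic and is erased in the same flask.

Key step: step 5

Remark: ring positions are given throughout in the indane numbering of the target (C4 CH2OAc, C5 CH2CH2Cl, C6 CH2OC(O)Pr, C7 H); benzene precursors are named as isophthalates.

**Route**

Step 1
Reactants: 1 dimethyl 2-bromoisophthalate
Product: 2 dimethyl 2-bromo-5-(4,4,5,5-tetramethyl-1,3,2-dioxaborolan-2-yl)isophthalate
Conditions: [Ir(OMe)(cod)]2 (1.5 mol %), 4,4′-di-tert-butyl-2,2′-bipyridine (3 mol %), B2pin2 (1.0 equiv), THF, 80 °C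
Reagents that add atoms: bis(pinacolato)diboron, CC1(C)OB(OC1(C)C)B1OC(C)(C)C(C)(C)O1
Why: Iridium-catalysed aromatic C–H borylation is governed by sterics, and in this 1,2,3-trisubstituted benzene only the C–H para to bromine has no ortho substituent, while the aryl bromide and the esters are tolerated.

Step 2
Reactants: 2 dimethyl 2-bromo-5-(4,4,5,5-tetramethyl-1,3,2-dioxaborolan-2-yl)isophthalate; 3 methallyl chloride (3-chloro-2-methylprop-1-ene)
Product: 4 dimethyl 2-bromo-5-(2-methylallyl)isophthalate
Conditions: (IPr)CuCl (5 mol %; IPr = 1,3-bis(2,6-diisopropylphenyl)imidazol-2-ylidene), KOt-Bu (1.1 equiv), THF, 40 °C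
Reagents that add atoms: none
Why: Copper-catalysed allyl–aryl coupling of an arylboronate with an allylic chloride: the alkoxide-activated boronate transmetalates to monovalent copper and the arylcopper substitutes the chloride, SN2 and SN2′ attack giving the same product for the symmetric 2-methylallyl unit, and the hindered aryl bromide should not react with copper under these conditions.

Step 3
Reactants: 4 dimethyl 2-bromo-5-(2-methylallyl)isophthalate
Product: 6 dimethyl 2-bromo-4-formyl-5-(2-methylallyl)isophthalate, via arylmagnesium chloride 5 (not isolated)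
Conditions: TMPMgCl·LiCl (1.3 equiv), THF, –20 °C; then DMF (3 equiv), –20 °C → rt; aqueous work-up
Reagents that add atoms: N,N-dimethylformamide, CN(C)C=O
Why: Directed ortho-magnesiation followed by formylation with DMF: the ester carbonyl guides the hindered amide base to the adjacent ring C–H (the two remaining ring hydrogens are equivalent), kinetic deprotonation there should outpace attack at the benzylic–allylic CH2, and the bromide and esters survive at low temperature.

Step 4
Reactants: 6 dimethyl 2-bromo-4-formyl-5-(2-methylallyl)isophthalate; 7 4-methylbenzenesulfonohydrazide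
Product: 8 dimethyl 2-bromo-5-(2-methylallyl)-4-[(E)-(tosylhydrazono)methyl]isophthalate
Conditions: MeOH, rt
Reagents that add atoms: none
Why: Condensation of the aldehyde with the sulfonyl hydrazide gives the hydrazone in its thermodynamically preferred E geometry, and the neutral conditions leave the neighbouring ester and the alkene untouched.

Step 5
Reactants: 8 dimethyl 2-bromo-5-(2-methylallyl)-4-[(E)-(tosylhydrazono)methyl]isophthalate
Product: 11 dimethyl 5-bromo-2,2-dimethylindane-4,6-dicarboxylate, via cyclised tosylhydrazide 9 (not isolated), via alkyldiazene 10 (not isolated)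
Conditions: Fe(acac)3 (30 mol %), PhSiH3 (2.5 equiv), THF/MeOH (1:1, degassed), rt; then NaOAc, MeOH, 65 °C
Reagents that add atoms: none
Why: Trivalent iron and phenylsilane form an iron hydride that transfers a hydrogen atom to the terminal CH2 of the methallyl group, which creates the second C2 methyl and a tertiary C2 radical; this nucleophilic radical adds to the hydrazone carbon on C3a, the resulting hydrazinyl radical is reduced by divalent iron and protonated to give 9, and warming with acetate expels toluenesulfinate to give diazene 10, which loses dinitrogen and leaves C3 as CH2. The closest known reactions are the iron-hydride reductive coupling of unactivated olefins with sulfonylhydrazones, including its traceless hydromethylation variant, and the intramolecular alkene–tosylhydrazone cyclisation run under the same conditions. The cyclopentane closes in the 5-exo-trig mode, with the C=N bond exocyclic to the new ring. No stereocentre survives, since C3 of 9 forms as a racemate and becomes a methylene. The step needs hydrogen-atom transfer to the alkene without reduction of the aryl bromide, the esters or the C=N bond, and it needs ring closure to be faster than a second hydrogen-atom transfer or capture by oxygen. The 1,1-disubstituted alkene is the best hydrogen-atom acceptor in the molecule, the ortho placement of radical and acceptor on the rigid benzene ring should make closure fast, and the solution is degassed.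

Step 6
Reactants: 11 dimethyl 5-bromo-2,2-dimethylindane-4,6-dicarboxylate; 12 potassium trifluoro(vinyl)borate
Product: 13 dimethyl 5-ethenyl-2,2-dimethylindane-4,6-dicarboxylate
Conditions: PdCl2(dppf)·CH2Cl2 (5 mol %), Cs2CO3 (3 equiv), THF/H2O (9:1), 80 °C
Reagents that add atoms: none
Why: Suzuki–Miyaura coupling: the bromide flanked by two esters is electron-poor enough for oxidative addition to zerovalent palladium, the small vinyl group transfers readily to the di-ortho-substituted position, and vinyl is chosen because it stays inert until the esters have been reduced and acylated.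

Step 7
Reactants: 13 dimethyl 5-ethenyl-2,2-dimethylindane-4,6-dicarboxylate
Product: 14 (5-ethenyl-2,2-dimethylindane-4,6-diyl)dimethanol
Conditions: LiAlH4, THF, 0 °C → rt; then H2O, aq NaOH
Reagents that add atoms: none
Why: Hydride reduction of both esters to the primary benzylic alcohols with LiAlH4, which does not add to the unactivated styrene double bond.

Step 8
Reactants: 14 (5-ethenyl-2,2-dimethylindane-4,6-diyl)dimethanol
Product: 15 [5-ethenyl-4-(hydroxymethyl)-2,2-dimethylindan-6-yl]methyl butanoate
Conditions: butanoyl chloride (1.0 equiv, slow addition), 2,4,6-collidine, CH2Cl2, –78 → –40 °C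
Reagents that add atoms: butanoyl chloride, CCCC(=O)Cl
Why: Sterically controlled acylation: the C6 carbinol has a single ortho substituent whereas the C4 carbinol is flanked by the vinyl group and the ring CH2 of C3, so one equivalent of acyl chloride with a hindered, non-nucleophilic pyridine base at low temperature should esterify C6 preferentially.

Step 9
Reactants: 15 [5-ethenyl-4-(hydroxymethyl)-2,2-dimethylindan-6-yl]methyl butanoate
Product: 16 [4-(acetoxymethyl)-5-ethenyl-2,2-dimethylindan-6-yl]methyl butanoate
Conditions: Ac2O, pyridine, DMAP (cat.), CH2Cl2, rt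
Reagents that add atoms: acetic anhydride, CC(=O)OC(C)=O
Why: DMAP-catalysed acylation of the remaining, more hindered primary alcohol with acetic anhydride should go to completion without disturbing the butanoate.

Step 10
Reactants: 16 [4-(acetoxymethyl)-5-ethenyl-2,2-dimethylindan-6-yl]methyl butanoate
Product: 18 [4-(acetoxymethyl)-5-(2-hydroxyethyl)-2,2-dimethylindan-6-yl]methyl butanoate, via alkylborane 17 (not isolated)
Conditions: 9-BBN, THF, 0 °C → rt; then 30% H2O2, aq NaOAc, 0 °C → rt
Reagents that add atoms: 9-borabicyclo[3.3.1]nonane, B1C2CCCC1CCC2; hydrogen peroxide, OO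
Why: Brown hydroboration–oxidation: 9-BBN places boron on the terminal carbon of the styrene with high anti-Markovnikov selectivity and does not reduce esters, and acetate-buffered peroxide converts C–B into C–OH without hydrolysing the acetate or the butanoate.

Step 11
Reactants: 18 [4-(acetoxymethyl)-5-(2-hydroxyethyl)-2,2-dimethylindan-6-yl]methyl butanoate
Product: 19 [4-(acetoxymethyl)-5-(2-chloroethyl)-2,2-dimethylindan-6-yl]methyl butanoate (CNP0321917.0)
Conditions: PPh3, N-chlorosuccinimide, THF, 0 °C → rt
Reagents that add atoms: N-chlorosuccinimide, O=C1CCC(=O)N1Cl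
Why: Appel-type chlorination: the alcohol is activated as an alkoxyphosphonium salt and displaced by chloride in an SN2 reaction at the primary carbon, under neutral conditions that spare both benzylic esters.

**Compound list**

1 | dimethyl 2-bromoisophthalate | COC(=O)c1cccc(C(=O)OC)c1Br | starting material
2 | dimethyl 2-bromo-5-(4,4,5,5-tetramethyl-1,3,2-dioxaborolan-2-yl)isophthalate | COC(=O)c1cc(B2OC(C)(C)C(C)(C)O2)cc(C(=O)OC)c1Br | intermediate
3 | methallyl chloride (3-chloro-2-methylprop-1-ene) | CC(=C)CCl | starting material
4 | dimethyl 2-bromo-5-(2-methylallyl)isophthalate | COC(=O)c1cc(CC(C)=C)cc(C(=O)OC)c1Br | intermediate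
5 | arylmagnesium chloride from 4, magnesium on the ring carbon between ester and methallyl group (not isolated) | COC(=O)c1cc(CC(C)=C)c([Mg]Cl)c(C(=O)OC)c1Br | intermediate
6 | dimethyl 2-bromo-4-formyl-5-(2-methylallyl)isophthalate | COC(=O)c1cc(CC(C)=C)c(C=O)c(C(=O)OC)c1Br | intermediate
7 | 4-methylbenzenesulfonohydrazide | Cc1ccc(S(=O)(=O)NN)cc1 | starting material
8 | dimethyl 2-bromo-5-(2-methylallyl)-4-[(E)-(tosylhydrazono)methyl]isophthalate | COC(=O)c1cc(CC(C)=C)c(/C=N/NS(=O)(=O)c2ccc(C)cc2)c(C(=O)OC)c1Br | intermediate
9 | dimethyl 5-bromo-2,2-dimethyl-3-(2-tosylhydrazinyl)indane-4,6-dicarboxylate, racemic at C3 (not isolated) | COC(=O)c1cc2c(c(C(=O)OC)c1Br)C(NNS(=O)(=O)c3ccc(C)cc3)C(C)(C)C2 | intermediate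
10 | dimethyl 5-bromo-3-diazenyl-2,2-dimethylindane-4,6-dicarboxylate, racemic at C3 (not isolated) | COC(=O)c1cc2c(c(C(=O)OC)c1Br)C(N=N)C(C)(C)C2 | intermediate
11 | dimethyl 5-bromo-2,2-dimethylindane-4,6-dicarboxylate | COC(=O)c1cc2c(c(C(=O)OC)c1Br)CC(C)(C)C2 | intermediate
12 | potassium trifluoro(vinyl)borate | [K+].C=C[B-](F)(F)F | starting material
13 | dimethyl 5-ethenyl-2,2-dimethylindane-4,6-dicarboxylate | COC(=O)c1cc2c(c(C(=O)OC)c1C=C)CC(C)(C)C2 | intermediate
14 | (5-ethenyl-2,2-dimethylindane-4,6-diyl)dimethanol | OCc1cc2c(c(CO)c1C=C)CC(C)(C)C2 | intermediate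
15 | [5-ethenyl-4-(hydroxymethyl)-2,2-dimethylindan-6-yl]methyl butanoate | CCCC(=O)OCc1cc2c(c(CO)c1C=C)CC(C)(C)C2 | intermediate
16 | [4-(acetoxymethyl)-5-ethenyl-2,2-dimethylindan-6-yl]methyl butanoate | CCCC(=O)OCc1cc2c(c(COC(C)=O)c1C=C)CC(C)(C)C2 | intermediate
17 | B-alkyl-9-borabicyclo[3.3.1]nonane from 16, boron on the terminal side-chain carbon (not isolated) | CCCC(=O)OCc1cc2c(c(COC(C)=O)c1CCB3C4CCCC3CCC4)CC(C)(C)C2 | intermediate
18 | [4-(acetoxymethyl)-5-(2-hydroxyethyl)-2,2-dimethylindan-6-yl]methyl butanoate | CCCC(=O)OCc1cc2c(c(COC(C)=O)c1CCO)CC(C)(C)C2 | intermediate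
19 | [4-(acetoxymethyl)-5-(2-chloroethyl)-2,2-dimethylindan-6-yl]methyl butanoate (CNP0321917.0) | CCCC(=O)OCc1cc2c(c(COC(C)=O)c1CCCl)CC(C)(C)C2 | target

**Step count and risks**

Total step count: 11. Longest linear sequence: 11 steps (1 → 19); the route is fully linear.

Steps most likely to fail, most doubtful first:

Step 8. The two primary benzylic hydroxyls may not be discriminated well enough, so that the butanoyl group is spread over C6 and C4 and some double acylation occurs. The fallback moves the differentiation to the ester stage, where the steric gap is much larger. It sets out from 13: the C6 ester, which has only one ortho substituent, is saponified selectively (LiOH, THF/MeOH/H2O, rt) to 5-ethenyl-4-(methoxycarbonyl)-2,2-dimethylindane-6-carboxylic acid F1, the C4 ester being shielded on both sides. LiEt3BH (THF, 0 °C → rt) then reduces the remaining ester in the presence of the carboxylate to 5-ethenyl-4-(hydroxymethyl)-2,2-dimethylindane-6-carboxylic acid F2. Acetylation (Ac2O, pyridine, aqueous work-up) gives 4-(acetoxymethyl)-5-ethenyl-2,2-dimethylindane-6-carboxylic acid F3. Activation as the mixed carbonic anhydride (isobutyl chloroformate, N-methylmorpholine, THF, –10 °C) and reduction with NaBH4 (THF/H2O, 0 °C) gives [5-ethenyl-6-(hydroxymethyl)-2,2-dimethylindan-4-yl]methyl acetate F4. Butanoylation (butanoyl chloride, pyridine, DMAP) comes back to the route at 16.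

Step 5. The tertiary radical may be quenched by a second hydrogen-atom transfer or by traces of oxygen before it closes, or the cyclised hydrazide may fragment sluggishly. The fallback keeps the C2–C3 disconnection but generates the radical by halogen abstraction in a tin hydride chain and uses a self-fragmenting acceptor. It sets out from 6: Markovnikov addition of HBr (HBr in AcOH, 0 °C) gives dimethyl 2-bromo-5-(2-bromo-2-methylpropyl)-4-formylisophthalate F5. Condensation with 1-amino-2-phenylaziridine (acetate salt, CH2Cl2, 0 °C) gives dimethyl 2-bromo-5-(2-bromo-2-methylpropyl)-4-{(E)-[(2-phenylaziridin-1-yl)imino]methyl}isophthalate F6. Bu3SnH with AIBN (benzene, 80 °C, slow addition) abstracts the tertiary bromine, the radical closes 5-exo onto the imine carbon, the aminyl radical fragments with loss of styrene and dinitrogen, and the C3 radical takes hydrogen from the stannane. This comes back to the route at 11.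

Step 3. Deprotonation may occur at the doubly activated benzylic–allylic CH2 (with alkene migration), or the arylmagnesium may attack an ester, instead of clean ortho-formylation. The fallback avoids a strong base next to the methallyl group by letting a phenol direct the formylation and introducing the methallyl group last. It sets out from 2: oxidation of the boronate (NaBO3·4H2O, THF/H2O, rt) gives dimethyl 2-bromo-5-hydroxyisophthalate F7. Magnesium-mediated ortho-formylation (MgCl2, Et3N, paraformaldehyde, MeCN, reflux; Casnati–Skattebøl) gives dimethyl 2-bromo-4-formyl-5-hydroxyisophthalate F8, the two positions ortho to the hydroxyl being equivalent. Triflation (Tf2O, pyridine, CH2Cl2, 0 °C) gives dimethyl 2-bromo-4-formyl-5-{[(trifluoromethyl)sulfonyl]oxy}isophthalate F9. Stille coupling with tributyl(2-methylallyl)stannane (PdCl2(PPh3)2, LiCl, DMF, 80 °C) should take place at the triflate in preference to the doubly flanked bromide and comes back to the route at 6.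

**Further compounds**

F1 | step 8 | 5-ethenyl-4-(methoxycarbonyl)-2,2-dimethylindane-6-carboxylic acid | OC(=O)c1cc2c(c(C(=O)OC)c1C=C)CC(C)(C)C2
F2 | step 8 | 5-ethenyl-4-(hydroxymethyl)-2,2-dimethylindane-6-carboxylic acid | OC(=O)c1cc2c(c(CO)c1C=C)CC(C)(C)C2
F3 | step 8 | 4-(acetoxymethyl)-5-ethenyl-2,2-dimethylindane-6-carboxylic acid | OC(=O)c1cc2c(c(COC(C)=O)c1C=C)CC(C)(C)C2
F4 | step 8 | [5-ethenyl-6-(hydroxymethyl)-2,2-dimethylindan-4-yl]methyl acetate | OCc1cc2c(c(COC(C)=O)c1C=C)CC(C)(C)C2
F5 | step 5 | dimethyl 2-bromo-5-(2-bromo-2-methylpropyl)-4-formylisophthalate | COC(=O)c1cc(CC(C)(C)Br)c(C=O)c(C(=O)OC)c1Br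
F6 | step 5 | dimethyl 2-bromo-5-(2-bromo-2-methylpropyl)-4-{(E)-[(2-phenylaziridin-1-yl)imino]methyl}isophthalate, racemic at the aziridine carbon | COC(=O)c1cc(CC(C)(C)Br)c(/C=N/N2CC2c3ccccc3)c(C(=O)OC)c1Br
F7 | step 3 | dimethyl 2-bromo-5-hydroxyisophthalate | COC(=O)c1cc(O)cc(C(=O)OC)c1Br
F8 | step 3 | dimethyl 2-bromo-4-formyl-5-hydroxyisophthalate | COC(=O)c1cc(O)c(C=O)c(C(=O)OC)c1Br
F9 | step 3 | dimethyl 2-bromo-4-formyl-5-{[(trifluoromethyl)sulfonyl]oxy}isophthalate | COC(=O)c1cc(OS(=O)(=O)C(F)(F)F)c(C=O)c(C(=O)OC)c1Br
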